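**Plan**

- Locants: benzofuran O1, C2, C3, C3a–C7a; ring A is the benzo ring, ring B the dihydrofuran, ring C the guaiacyl ring; the chain on C5 is C7', C8', C9'.
- Cuts, in retrosynthetic order: C7'–C8' (C5 aldehyde plus a benzoyloxy-allyl unit whose vinyl end is later trimmed to C9'H2OH); then, together, O1–C2 and the bond from C3 to its hydroxymethyl carbon; then the bond between ring A and the two-carbon bridge.
- Enabling feature: in ring B the ether oxygen O1 is bonded to C2 and the one-carbon branch to the adjacent C3, on opposite faces. This is the outcome of adding a phenol oxygen and a carbonyl carbon anti across the E double bond of a 2-hydroxystilbene.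
- Forward order: rings A and C are joined as the E-stilbene; palladium closes ring B with capture of CO; both esters become CH2OH and C5 an aldehyde; the chain is extended at C7'–C8'; the vinyl group is cleaved to C9'; protecting groups are removed.
- Stereochemistry: C2 from ligand-controlled choice of the alkene face on palladium; C3 from anti oxypalladation and retentive CO insertion (trans, also the stable epimer); C7' and C8' from the chiral iridium catalyst through a chair transition state (anti).

Key step: step 3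

Assumption: the sense of induction of the bisoxazoline (step 3) and of SEGPHOS (step 8) cannot be derived safely for this substrate; in step 3 the bisoxazoline enantiomer that delivers 5 as drawn is fixed by a first run; in step 8 (R) is written, and the mirror-image ligand is meant if the first run shows the opposite sense.
Assumption: 2-methoxy-4-vinylphenol, methyl 3-bromo-4-hydroxy-5-methoxybenzoate, acrolein and benzoic anhydride are taken as purchased.

**Route**

Step 1
Reactants: 1 2-methoxy-4-vinylphenol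
Product: 2 2-methoxy-4-vinylphenyl pivalate
Conditions: PivCl, Et3N, DMAP (cat.), CH2Cl2, 0 °C → rt
Reagents that add atoms: pivaloyl chloride, CC(C)(C)C(=O)Cl
Why: Acylation of the phenol (nucleophilic acyl substitution under DMAP catalysis) is routine, and the pivalate both survives the two palladium steps and lowers the donor strength of ring C.

Step 2
Reactants: 2 2-methoxy-4-vinylphenyl pivalate; 3 methyl 3-bromo-4-hydroxy-5-methoxybenzoate
Product: 4 methyl 4-hydroxy-3-methoxy-5-[(E)-2-(3-methoxy-4-pivaloyloxyphenyl)ethenyl]benzoate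
Conditions: Pd(OAc)2 (5 mol %), P(o-tol)3 (10 mol %), Et3N, DMF, 100 °C
Reagents that add atoms: none
Why: Mizoroki–Heck reaction: oxidative addition of zerovalent palladium into the C–Br bond, syn insertion of the styrene at its terminal carbon and syn β-hydride elimination give the E-stilbene, and tri-o-tolylphosphine/Et3N is the classical system that accepts unprotected bromophenols.

Step 3
Reactants: 4 methyl 4-hydroxy-3-methoxy-5-[(E)-2-(3-methoxy-4-pivaloyloxyphenyl)ethenyl]benzoate
Product: 5 dimethyl (2R,3R)-7-methoxy-2-[3-methoxy-4-(pivaloyloxy)phenyl]-2,3-dihydro-1-benzofuran-3,5-dicarboxylate (2,3-trans)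
Conditions: Pd(OCOCF3)2 (10 mol %), 2,2'-isopropylidenebis(4-phenyl-2-oxazoline) (12 mol %, one enantiomer, chosen for 2R,3R in 5), p-benzoquinone (2 equiv), CO (5 bar), MeOH/CH2Cl2 1:1, 0 °C → rt
Reagents that add atoms: carbon monoxide, [C-]#[O+]; methanol, CO
Why: Proposed new method: the cationic bisoxazoline complex of divalent palladium binds one face of the E double bond, the ortho phenol attacks C2 from outside the metal (anti oxypalladation) and places palladium on C3, CO inserts into the C3–Pd bond with retention, methanol cleaves the acyl–palladium species to the ester, and benzoquinone returns zerovalent palladium to the divalent state. The closest known reactions are the palladium-catalysed cyclisation–methoxycarbonylation of alkenyl phenols and 2-alkynylphenols under the same Pd(OCOCF3)2/bisoxazoline/benzoquinone/CO/MeOH system and the Wacker-type cyclisation of 2-hydroxystilbenes to 2-arylbenzofurans, which shows the same C–O bond forming on this substrate class; what is new is the interception of the C3–palladium intermediate by CO. Ring B closes in the 5-endo-trig mode, feasible because the nucleophile attacks a metal-bound alkene from outside, and the other regiochemistry would need a four-membered ring. C2 is set by the ligand-controlled choice of alkene face, and C3 follows from anti addition plus retentive insertion, giving the 2,3-trans ester, which is also the more stable epimer at this enolisable centre. The selectivity needed is CO insertion over β-hydride loss from C2 (the path to the benzofuran): the chelating ligand and CO fill the coordination sites, the C3–Pd bond is benzylic to ring A and can rest as an η3-benzyl, and secondary benzylic palladium alkyls on bisoxazoline ligands insert CO faster than they eliminate in CO/styrene copolymerisation. The pivalate on ring C keeps the new benzylic C2–O1 bond from ionising in the CF3CO2H that is released.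

Step 4
Reactants: 5 dimethyl (2R,3R)-7-methoxy-2-[3-methoxy-4-(pivaloyloxy)phenyl]-2,3-dihydro-1-benzofuran-3,5-dicarboxylate
Product: 6 4-[(2R,3S)-3,5-bis(hydroxymethyl)-7-methoxy-2,3-dihydro-1-benzofuran-2-yl]-2-methoxyphenol
Conditions: LiAlH4, THF, −20 → 0 °C; aqueous potassium sodium tartrate (KNaC4H4O6) work-up
Reagents that add atoms: none
Why: Hydride reduction with LiAlH4 converts both methyl esters into primary alcohols and cleaves the aryl pivalate in the same operation, the low temperature keeping the C3 ester enolate from expelling O1, and no bond at C2 or C3 is broken (the C3 descriptor changes from R to S through CIP priorities only).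

Step 5
Reactants: 6 4-[(2R,3S)-3,5-bis(hydroxymethyl)-7-methoxy-2,3-dihydro-1-benzofuran-2-yl]-2-methoxyphenol
Product: 7 (2R,3S)-2-(4-hydroxy-3-methoxyphenyl)-3-(hydroxymethyl)-7-methoxy-2,3-dihydro-1-benzofuran-5-carbaldehyde
Conditions: activated MnO2 (excess), EtOAc, rt
Reagents that add atoms: none
Why: MnO2 oxidises benzylic alcohols selectively, so the C5 hydroxymethyl group on electron-rich ring A should go to the aldehyde while the non-benzylic C3 hydroxymethyl group stays, and guaiacyl phenols are tolerated as in the oxidation of vanillyl alcohol to vanillin.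

Step 6
Reactants: 7 (2R,3S)-2-(4-hydroxy-3-methoxyphenyl)-3-(hydroxymethyl)-7-methoxy-2,3-dihydro-1-benzofuran-5-carbaldehyde
Product: 8 (2R,3S)-7-methoxy-2-{3-methoxy-4-[(triisopropylsilyl)oxy]phenyl}-3-{[(triisopropylsilyl)oxy]methyl}-2,3-dihydro-1-benzofuran-5-carbaldehyde
Conditions: TIPSCl (2.5 equiv), imidazole, DMF, rt
Reagents that add atoms: chlorotriisopropylsilane, CC(C)[Si](Cl)(C(C)C)C(C)C
Why: Silyl ether formation (TIPSCl/imidazole) covers the phenol and the primary alcohol in one operation, and the triisopropylsilyl aryl ether is robust enough for the mildly basic allylation, ozone and borohydride that follow.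

Step 7
Reactants: 9 acrolein; 10 benzoic anhydride
Product: 11 prop-2-ene-1,1-diyl dibenzoate
Conditions: H2SO4 (cat.), CH2Cl2, 0 °C → rt
Reagents that add atoms: none
Why: Acid-catalysed acylal formation (1,1-diacylation of an aldehyde by an anhydride) gives the allylic gem-dibenzoate, 1,2-addition to the carbonyl group being preferred over conjugate addition at low temperature.

Step 8
Reactants: 8 (2R,3S)-7-methoxy-2-{3-methoxy-4-[(triisopropylsilyl)oxy]phenyl}-3-{[(triisopropylsilyl)oxy]methyl}-2,3-dihydro-1-benzofuran-5-carbaldehyde; 11 prop-2-ene-1,1-diyl dibenzoate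
Product: 12 (1S,2R)-1-hydroxy-1-[(2R,3S)-7-methoxy-2-{3-methoxy-4-[(triisopropylsilyl)oxy]phenyl}-3-{[(triisopropylsilyl)oxy]methyl}-2,3-dihydro-1-benzofuran-5-yl]but-3-en-2-yl benzoate
Conditions: [Ir(cod)Cl]2 (2.5 mol %), (R)-SEGPHOS (5 mol %), 4-cyano-3-nitrobenzoic acid (10 mol %), K3PO4 (20 mol %), i-PrOH (2 equiv), THF, 60 °C
Reagents that add atoms: none
Why: Iridium-catalysed transfer-hydrogenative carbonyl (α-benzoyloxy)allylation (Krische-type allylation with an allylic gem-dicarboxylate): loss of one benzoate gives a benzoyloxy-substituted π-allyl iridium complex, isopropanol delivers the reducing equivalents, and the (E)-σ-allyl species adds to the aldehyde through a closed chair transition state, which fixes the anti (erythro) relation of C7' and C8', while the cyclometalated SEGPHOS catalyst selects the aldehyde face (7'S,8'R) without influence from the remote C2 and C3.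

Step 9
Reactants: 12 (1S,2R)-1-hydroxy-1-[(2R,3S)-7-methoxy-2-{3-methoxy-4-[(triisopropylsilyl)oxy]phenyl}-3-{[(triisopropylsilyl)oxy]methyl}-2,3-dihydro-1-benzofuran-5-yl]but-3-en-2-yl benzoate
Product: 14 (1S,2R)-1,3-dihydroxy-1-[(2R,3S)-7-methoxy-2-{3-methoxy-4-[(triisopropylsilyl)oxy]phenyl}-3-{[(triisopropylsilyl)oxy]methyl}-2,3-dihydro-1-benzofuran-5-yl]propan-2-yl benzoate, via benzoyloxy aldehyde 13 (not isolated)
Conditions: O3, CH2Cl2/MeOH, −78 °C (Sudan Red 7B as end-point indicator); then NaBH4, −78 → 0 °C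
Reagents that add atoms: ozone, [O-][O+]=O
Why: Ozonolysis with reductive work-up: the terminal vinyl group reacts with ozone far faster than the alkoxy arenes (the dye marks the end point), and NaBH4 reduces the resulting aldehyde to C9'H2OH without touching C7' or C8' (a 1,2-benzoyl shift, should it occur, proceeds with retention and is erased in step 10).

Step 10
Reactants: 14 (1S,2R)-1,3-dihydroxy-1-[(2R,3S)-7-methoxy-2-{3-methoxy-4-[(triisopropylsilyl)oxy]phenyl}-3-{[(triisopropylsilyl)oxy]methyl}-2,3-dihydro-1-benzofuran-5-yl]propan-2-yl benzoate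
Product: 16 (1S,2R)-1-[(2R,3S)-2-(4-hydroxy-3-methoxyphenyl)-3-(hydroxymethyl)-7-methoxy-2,3-dihydro-1-benzofuran-5-yl]propane-1,2,3-triol, via desilylated benzoate 15 (not isolated)
Conditions: TBAF, THF, 0 °C → rt; then K2CO3 (cat.), MeOH, rt
Reagents that add atoms: none
Why: Fluoride cleaves both Si–O bonds and carbonate-catalysed transesterification then removes the benzoate as methyl benzoate; no C–O bond at a stereocentre is broken, and acid is avoided because C7'–OH and C2–O1 are p-oxybenzylic.

**Compound list**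

1 | 2-methoxy-4-vinylphenol | COc1cc(C=C)ccc1O | starting material
2 | 2-methoxy-4-vinylphenyl pivalate | COc1cc(C=C)ccc1OC(=O)C(C)(C)C | intermediate
3 | methyl 3-bromo-4-hydroxy-5-methoxybenzoate | COC(=O)c1cc(Br)c(O)c(OC)c1 | starting material
4 | methyl 4-hydroxy-3-methoxy-5-[(E)-2-(3-methoxy-4-pivaloyloxyphenyl)ethenyl]benzoate | COC(=O)c1cc(OC)c(O)c(/C=C/c2ccc(OC(=O)C(C)(C)C)c(OC)c2)c1 | intermediate
5 | dimethyl (2R,3R)-7-methoxy-2-[3-methoxy-4-(pivaloyloxy)phenyl]-2,3-dihydro-1-benzofuran-3,5-dicarboxylate | COc1cc([C@@H]2Oc3c(OC)cc(C(=O)OC)cc3[C@H]2C(=O)OC)ccc1OC(=O)C(C)(C)C | intermediate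
6 | 4-[(2R,3S)-3,5-bis(hydroxymethyl)-7-methoxy-2,3-dihydro-1-benzofuran-2-yl]-2-methoxyphenol | COc1cc([C@@H]2Oc3c(OC)cc(CO)cc3[C@H]2CO)ccc1O | intermediate
7 | (2R,3S)-2-(4-hydroxy-3-methoxyphenyl)-3-(hydroxymethyl)-7-methoxy-2,3-dihydro-1-benzofuran-5-carbaldehyde | COc1cc([C@@H]2Oc3c(OC)cc(C=O)cc3[C@H]2CO)ccc1O | intermediate
8 | (2R,3S)-7-methoxy-2-{3-methoxy-4-[(triisopropylsilyl)oxy]phenyl}-3-{[(triisopropylsilyl)oxy]methyl}-2,3-dihydro-1-benzofuran-5-carbaldehyde | COc1cc([C@@H]2Oc3c(OC)cc(C=O)cc3[C@H]2CO[Si](C(C)C)(C(C)C)C(C)C)ccc1O[Si](C(C)C)(C(C)C)C(C)C | intermediate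
9 | acrolein | C=CC=O | starting material
10 | benzoic anhydride | O=C(OC(=O)c1ccccc1)c1ccccc1 | starting material
11 | prop-2-ene-1,1-diyl dibenzoate | C=CC(OC(=O)c1ccccc1)OC(=O)c1ccccc1 | intermediate
12 | (1S,2R)-1-hydroxy-1-[(2R,3S)-7-methoxy-2-{3-methoxy-4-[(triisopropylsilyl)oxy]phenyl}-3-{[(triisopropylsilyl)oxy]methyl}-2,3-dihydro-1-benzofuran-5-yl]but-3-en-2-yl benzoate | COc1cc([C@@H]2Oc3c(OC)cc([C@H](O)[C@H](OC(=O)c4ccccc4)C=C)cc3[C@H]2CO[Si](C(C)C)(C(C)C)C(C)C)ccc1O[Si](C(C)C)(C(C)C)C(C)C | intermediate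
13 | (2S,3S)-3-hydroxy-3-[(2R,3S)-7-methoxy-2-{3-methoxy-4-[(triisopropylsilyl)oxy]phenyl}-3-{[(triisopropylsilyl)oxy]methyl}-2,3-dihydro-1-benzofuran-5-yl]-1-oxopropan-2-yl benzoate | COc1cc([C@@H]2Oc3c(OC)cc([C@H](O)[C@H](OC(=O)c4ccccc4)C=O)cc3[C@H]2CO[Si](C(C)C)(C(C)C)C(C)C)ccc1O[Si](C(C)C)(C(C)C)C(C)C | intermediate (not isolated)
14 | (1S,2R)-1,3-dihydroxy-1-[(2R,3S)-7-methoxy-2-{3-methoxy-4-[(triisopropylsilyl)oxy]phenyl}-3-{[(triisopropylsilyl)oxy]methyl}-2,3-dihydro-1-benzofuran-5-yl]propan-2-yl benzoate | COc1cc([C@@H]2Oc3c(OC)cc([C@H](O)[C@H](OC(=O)c4ccccc4)CO)cc3[C@H]2CO[Si](C(C)C)(C(C)C)C(C)C)ccc1O[Si](C(C)C)(C(C)C)C(C)C | intermediate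
15 | (1S,2R)-1,3-dihydroxy-1-[(2R,3S)-2-(4-hydroxy-3-methoxyphenyl)-3-(hydroxymethyl)-7-methoxy-2,3-dihydro-1-benzofuran-5-yl]propan-2-yl benzoate | COc1cc([C@@H]2Oc3c(OC)cc([C@H](O)[C@H](OC(=O)c4ccccc4)CO)cc3[C@H]2CO)ccc1O | intermediate (not isolated)
16 | (1S,2R)-1-[(2R,3S)-2-(4-hydroxy-3-methoxyphenyl)-3-(hydroxymethyl)-7-methoxy-2,3-dihydro-1-benzofuran-5-yl]propane-1,2,3-triol | COc1cc([C@@H]2Oc3c(OC)cc([C@H](O)[C@H](O)CO)cc3[C@H]2CO)ccc1O | target

**Count**

Total steps: 10. Longest linear sequence: 9 (steps 1–6 and 8–10; step 7 makes the allyl donor).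

**Steps most likely to fail**

Step 3 (the proposed method). β-Hydride loss from C2 may outrun CO insertion, so that ring B aromatises. The ligand may discriminate the alkene faces poorly. The alkene may be methoxycarbonylated intermolecularly before the phenol attacks.

Fallback, known chemistry, from 3 back to 6: ring B is closed by an enantioselective rhodium-carbenoid C–H insertion that forms C2–C3.
- Vanillyl alcohol is acylated at the phenol only (PivCl, aqueous NaOH, CH2Cl2) to 4-(hydroxymethyl)-2-methoxyphenyl pivalate F1.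
- Mitsunobu etherification of phenol 3 with this alcohol (PPh3, DIAD, THF) gives methyl 3-bromo-5-methoxy-4-{[3-methoxy-4-(pivaloyloxy)phenyl]methoxy}benzoate F2.
- Palladium-catalysed coupling of the aryl bromide with the Reformatsky reagent of tert-butyl bromoacetate (Pd(dba)2, P(t-Bu)3, THF, rt) gives methyl 3-(2-tert-butoxy-2-oxoethyl)-5-methoxy-4-{[3-methoxy-4-(pivaloyloxy)phenyl]methoxy}benzoate F3.
- Diazo transfer (p-acetamidobenzenesulfonyl azide, DBU, MeCN) gives methyl 3-(2-tert-butoxy-1-diazo-2-oxoethyl)-5-methoxy-4-{[3-methoxy-4-(pivaloyloxy)phenyl]methoxy}benzoate F4.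
- Dirhodium tetrakis[N-phthaloyl-(S)-tert-leucinate], Rh2(S-PTTL)4 (antipode chosen for 2R), in toluene at low temperature should insert the carbenoid into the benzylic C–H bond next to the ether oxygen and give 3-tert-butyl 5-methyl (2R,3S)-7-methoxy-2-[3-methoxy-4-(pivaloyloxy)phenyl]-2,3-dihydro-1-benzofuran-3,5-dicarboxylate (cis) F5.
- NaOMe in MeOH epimerises C3 to the trans series and removes the pivalate, giving 3-tert-butyl 5-methyl (2R,3R)-2-(4-hydroxy-3-methoxyphenyl)-7-methoxy-2,3-dihydro-1-benzofuran-3,5-dicarboxylate F6.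
- LiAlH4 as in step 4 then gives 6.

Step 8. The aldehyde may be reduced to the benzylic alcohol faster than it is allylated. The anti selectivity may erode through equilibration of the σ-allyl geometry. The benzoate may migrate or be lost under the basic conditions. The sense of induction is not secured in advance.

Fallback from 8 back to 16: a stoichiometric, reagent-controlled Brown-type allylboration replaces the catalytic coupling and delivers the free diol.
- Hydroboration of 2-(propa-1,2-dien-1-yl)-1,3,2-dioxaborinane with Ipc2BH gives the [(E)-γ-borylallyl]diisopinocampheylborane. The antipode from (−)-α-pinene is expected to give 7'S.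
- Addition to 8 at −78 °C through a chair transition state and oxidation (H2O2, NaOH, 0 °C) should give (1S,2R)-1-[(2R,3S)-7-methoxy-2-{3-methoxy-4-[(triisopropylsilyl)oxy]phenyl}-3-{[(triisopropylsilyl)oxy]methyl}-2,3-dihydro-1-benzofuran-5-yl]but-3-ene-1,2-diol F7.
- Ozonolysis with NaBH4 work-up as in step 9 gives (1S,2R)-1-[(2R,3S)-7-methoxy-2-{3-methoxy-4-[(triisopropylsilyl)oxy]phenyl}-3-{[(triisopropylsilyl)oxy]methyl}-2,3-dihydro-1-benzofuran-5-yl]propane-1,2,3-triol F8.
- TBAF in THF then gives 16.

Step 2. Oxidative addition into the electron-rich bromophenoxide may be slow. Arylation at the internal alkene carbon would give the 1,1-diarylethene. The pivaloyl group may transfer to the phenoxide in hot base.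

Fallback from 2 back to 4: the alkene geometry is fixed before the rings are joined.
- Cross-metathesis of 2 with vinylboronic acid pinacol ester (second-generation Grubbs catalyst, (H2IMes)(PCy3)Cl2Ru=CHPh, CH2Cl2, 40 °C) gives 2-methoxy-4-[(E)-2-(4,4,5,5-tetramethyl-1,3,2-dioxaborolan-2-yl)ethenyl]phenyl pivalate F9.
- Suzuki–Miyaura coupling with bromophenol 3 (Pd(dppf)Cl2, K3PO4, dioxane/H2O, 70 °C) gives 4.

**Further compounds**

F1 | step 3 | 4-(hydroxymethyl)-2-methoxyphenyl pivalate | COc1cc(CO)ccc1OC(=O)C(C)(C)C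
F2 | step 3 | methyl 3-bromo-5-methoxy-4-{[3-methoxy-4-(pivaloyloxy)phenyl]methoxy}benzoate | COC(=O)c1cc(Br)c(OCc2ccc(OC(=O)C(C)(C)C)c(OC)c2)c(OC)c1
F3 | step 3 | methyl 3-(2-tert-butoxy-2-oxoethyl)-5-methoxy-4-{[3-methoxy-4-(pivaloyloxy)phenyl]methoxy}benzoate | COC(=O)c1cc(CC(=O)OC(C)(C)C)c(OCc2ccc(OC(=O)C(C)(C)C)c(OC)c2)c(OC)c1
F4 | step 3 | methyl 3-(2-tert-butoxy-1-diazo-2-oxoethyl)-5-methoxy-4-{[3-methoxy-4-(pivaloyloxy)phenyl]methoxy}benzoate | COC(=O)c1cc(C(=[N+]=[N-])C(=O)OC(C)(C)C)c(OCc2ccc(OC(=O)C(C)(C)C)c(OC)c2)c(OC)c1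
F5 | step 3 | 3-tert-butyl 5-methyl (2R,3S)-7-methoxy-2-[3-methoxy-4-(pivaloyloxy)phenyl]-2,3-dihydro-1-benzofuran-3,5-dicarboxylate (cis) | COc1cc([C@@H]2Oc3c(OC)cc(C(=O)OC)cc3[C@@H]2C(=O)OC(C)(C)C)ccc1OC(=O)C(C)(C)C
F6 | step 3 | 3-tert-butyl 5-methyl (2R,3R)-2-(4-hydroxy-3-methoxyphenyl)-7-methoxy-2,3-dihydro-1-benzofuran-3,5-dicarboxylate (trans) | COc1cc([C@@H]2Oc3c(OC)cc(C(=O)OC)cc3[C@H]2C(=O)OC(C)(C)C)ccc1O
F7 | step 8 | (1S,2R)-1-[(2R,3S)-7-methoxy-2-{3-methoxy-4-[(triisopropylsilyl)oxy]phenyl}-3-{[(triisopropylsilyl)oxy]methyl}-2,3-dihydro-1-benzofuran-5-yl]but-3-ene-1,2-diol | COc1cc([C@@H]2Oc3c(OC)cc([C@H](O)[C@H](O)C=C)cc3[C@H]2CO[Si](C(C)C)(C(C)C)C(C)C)ccc1O[Si](C(C)C)(C(C)C)C(C)C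
F8 | step 8 | (1S,2R)-1-[(2R,3S)-7-methoxy-2-{3-methoxy-4-[(triisopropylsilyl)oxy]phenyl}-3-{[(triisopropylsilyl)oxy]methyl}-2,3-dihydro-1-benzofuran-5-yl]propane-1,2,3-triol | COc1cc([C@@H]2Oc3c(OC)cc([C@H](O)[C@H](O)CO)cc3[C@H]2CO[Si](C(C)C)(C(C)C)C(C)C)ccc1O[Si](C(C)C)(C(C)C)C(C)C
F9 | step 2 | 2-methoxy-4-[(E)-2-(4,4,5,5-tetramethyl-1,3,2-dioxaborolan-2-yl)ethenyl]phenyl pivalate | COc1cc(/C=C/B2OC(C)(C)C(C)(C)O2)ccc1OC(=O)C(C)(C)C
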